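**Plan**
- Retrosynthetic cuts, in order: the two O–benzyl bonds at O5 and O7; the lactone at O1–C2 and C2–C3; the aryl–alkenyl bond C4a–C4; the C–I bond; and the aryl–acyl bond C8–C(=O) at the phloroglucinol stage.
- Enabling feature: in the chroman-2-one ring, C2 is a single carbonyl carbon bonded only to O1 and the C3 methylene. It can therefore be delivered as CO to a 2-(1-phenylethenyl)phenol of ring A, whose inner alkene carbon becomes C4 and whose phenol oxygen becomes O1.
- Forward order: the side chain is joined to phloroglucinol first, two hydroxyls are benzylated, the position ortho to the remaining chelated hydroxyl is iodinated and coupled with a 1-phenylvinyl boronate, the lactone ring is closed by cyclocarbonylation, and the benzyl ethers are removed.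
- Regiochemistry: the ketone is in place before ring closure and the only free hydroxyl lies between ketone and alkene, so the lactone can only close onto that oxygen and the acyl group ends at C8, not C6.
- Stereochemistry: the single stereocentre C4 (S) is set by the chiral bisphosphine–palladium hydride in the cyclocarbonylation; no later step touches it.

Key step: step 5

Assumption: the sense of induction of a bisphosphine in this hydropalladation cannot be predicted, so the ligand in step 5 is used as whichever antipode a first trial shows to give the (S)-lactone.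

**Step 1**
Reactants: 1 phloroglucinol; 2 3-(4-methoxyphenyl)propanoic acid
Product: 3 3-(4-methoxyphenyl)-1-(2,4,6-trihydroxyphenyl)propan-1-one
Conditions: BF3·OEt2 (Lewis acid and solvent), 85 °C; aq. NaOAc work-up
Reagents that add atoms: none
Why: Friedel–Crafts C-acylation of the symmetric, strongly activated triol by the BF3-activated acid should stop after one acyl group because the first ketone deactivates the ring, while the anisyl ring of 2 is too weak a nucleophile to compete and could only cyclise at a position meta to its methoxy group.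

**Step 2**
Reactants: 3 3-(4-methoxyphenyl)-1-(2,4,6-trihydroxyphenyl)propan-1-one
Product: 4 1-[2,4-bis(benzyloxy)-6-hydroxyphenyl]-3-(4-methoxyphenyl)propan-1-one
Conditions: BnBr (2.1 equiv), K2CO3, DMF, rt
Reagents that add atoms: benzyl bromide, BrCc1ccccc1
Why: Williamson etherification with a mild base should alkylate the para hydroxyl and one ortho hydroxyl, whereas the second ortho hydroxyl, held in a hydrogen bond to the ketone, is the least nucleophilic and stays free, as is usual for acylphloroglucinols.

**Step 3**
Reactants: 4 1-[2,4-bis(benzyloxy)-6-hydroxyphenyl]-3-(4-methoxyphenyl)propan-1-one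
Product: 5 1-[4,6-bis(benzyloxy)-2-hydroxy-3-iodophenyl]-3-(4-methoxyphenyl)propan-1-one
Conditions: NIS (1.05 equiv), DMF, 0 °C to rt, dark
Reagents that add atoms: N-iodosuccinimide, O=C1CCC(=O)N1I
Why: Electrophilic aromatic iodination without strong acid should touch only the phenolic ring and go to the carbon ortho to the free hydroxyl and para to a benzyloxy group rather than to the carbon squeezed between two benzyloxy groups, the usual outcome for 2-hydroxy-4,6-dialkoxyaryl ketones.

**Step 4**
Reactants: 5 1-[4,6-bis(benzyloxy)-2-hydroxy-3-iodophenyl]-3-(4-methoxyphenyl)propan-1-one; 6 4,4,5,5-tetramethyl-2-(1-phenylethenyl)-1,3,2-dioxaborolane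
Product: 7 1-[4,6-bis(benzyloxy)-2-hydroxy-3-(1-phenylethenyl)phenyl]-3-(4-methoxyphenyl)propan-1-one
Conditions: Pd(OAc)2 (5 mol%), SPhos (10 mol%), K3PO4, 6 (1.5 equiv), toluene/H2O, 80 °C
Reagents that add atoms: none
Why: Suzuki–Miyaura coupling, in which zerovalent palladium carrying the electron-rich biaryl phosphine SPhos should insert into the doubly ortho-substituted C–I bond, the free phenol is tolerated as its phenoxide, and the alkenyl group is transferred with its 1,1-substitution intact.

**Step 5**
Reactants: 7 1-[4,6-bis(benzyloxy)-2-hydroxy-3-(1-phenylethenyl)phenyl]-3-(4-methoxyphenyl)propan-1-one; 8 carbon monoxide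
Product: 9 (4S)-5,7-bis(benzyloxy)-8-[3-(4-methoxyphenyl)propanoyl]-4-phenylchroman-2-one
Conditions: Pd(OAc)2 (5 mol%), DTBM-SEGPHOS (6 mol%, the antipode that furnishes (S)-9; DIOP and SDP-type ligands in the screen), TsOH·H2O (10 mol%), CO (30 bar), toluene, 90 °C
Reagents that add atoms: none
Why: A palladium hydride formed from Pd(OAc)2, the bisphosphine and TsOH should add across the 1,1-diarylethene with hydrogen to the diaryl-substituted carbon (the future C4) and palladium to the CH2 terminus, CO then inserts into the primary alkyl–palladium bond (C2–C3), and the neighbouring phenol cleaves the acyl palladium (O1–C2) and regenerates the hydride. The closest known reaction type is the palladium-catalysed cyclocarbonylation (intramolecular hydroesterification) of 2-alkenylphenols to chroman-2-ones, including enantioselective runs on 1,1-disubstituted alkenes that carry an ortho OH or NH2. The lactone ring closes 6-exo-trig, the phenol oxygen attacking the acyl carbon whose C=O stays outside the new ring. C4 is controlled by the chiral bisphosphine on palladium, which selects one alkene face in the hydropalladation (or, should that step be reversible, in the CO insertion that follows). The step needs linear regiochemistry and face selection: the alternative tertiary dibenzylic palladium alkyl is too crowded and would lead to a five-membered lactone with a quaternary carbon, the alkene has no allylic hydrogen and cannot isomerise, and the pentasubstituted aryl, pushed out of the alkene plane by its two ortho substituents, differs sharply in shape from the coplanar phenyl. The benzyl ethers, the ketone and the methyl ether should be inert to the weakly acidic, hydrogen-free CO atmosphere.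

**Step 6**
Reactants: 9 (4S)-5,7-bis(benzyloxy)-8-[3-(4-methoxyphenyl)propanoyl]-4-phenylchroman-2-one
Product: 10 (4S)-5,7-dihydroxy-8-[3-(4-methoxyphenyl)propanoyl]-4-phenylchroman-2-one (CNP0240692.1)
Conditions: H2 (1 atm), Pd/C (10 wt% palladium on carbon), EtOAc, rt
Reagents that add atoms: none
Why: Hydrogenolysis of the two benzyl ethers in a neutral aprotic solvent should leave the methyl ether, the hydrogen-bonded aryl ketone and the lactone untouched, and C4, which carries only C–C and C–H bonds, keeps its configuration.

**Compound list**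
1 | phloroglucinol (benzene-1,3,5-triol) | Oc1cc(O)cc(O)c1 | starting material
2 | 3-(4-methoxyphenyl)propanoic acid | COc1ccc(CCC(=O)O)cc1 | starting material
3 | 3-(4-methoxyphenyl)-1-(2,4,6-trihydroxyphenyl)propan-1-one | COc1ccc(CCC(=O)c2c(O)cc(O)cc2O)cc1 | intermediate
4 | 1-[2,4-bis(benzyloxy)-6-hydroxyphenyl]-3-(4-methoxyphenyl)propan-1-one | COc1ccc(CCC(=O)c2c(O)cc(OCc3ccccc3)cc2OCc2ccccc2)cc1 | intermediate
5 | 1-[4,6-bis(benzyloxy)-2-hydroxy-3-iodophenyl]-3-(4-methoxyphenyl)propan-1-one | COc1ccc(CCC(=O)c2c(O)c(I)c(OCc3ccccc3)cc2OCc2ccccc2)cc1 | intermediate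
6 | 4,4,5,5-tetramethyl-2-(1-phenylethenyl)-1,3,2-dioxaborolane | C=C(c1ccccc1)B1OC(C)(C)C(C)(C)O1 | starting material
7 | 1-[4,6-bis(benzyloxy)-2-hydroxy-3-(1-phenylethenyl)phenyl]-3-(4-methoxyphenyl)propan-1-one | COc1ccc(CCC(=O)c2c(O)c(C(=C)c3ccccc3)c(OCc3ccccc3)cc2OCc2ccccc2)cc1 | intermediate
8 | carbon monoxide | [C-]#[O+] | starting material
9 | (4S)-5,7-bis(benzyloxy)-8-[3-(4-methoxyphenyl)propanoyl]-4-phenylchroman-2-one | COc1ccc(CCC(=O)c2c(OCc3ccccc3)cc(OCc3ccccc3)c3c2OC(=O)C[C@H]3c2ccccc2)cc1 | intermediate
10 | (4S)-5,7-dihydroxy-8-[3-(4-methoxyphenyl)propanoyl]-4-phenylchroman-2-one | COc1ccc(CCC(=O)c2c(O)cc(O)c3c2OC(=O)C[C@H]3c2ccccc2)cc1 | target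

Total step count: 6. Longest linear sequence: 6 steps (1 → 3 → 4 → 5 → 7 → 9 → 10).

**Steps most likely to fail**

Step 5. What may go wrong: weak discrimination of the alkene faces by the ligand, slow cleavage of the acyl palladium by the hindered, hydrogen-bonded phenol, or acid-promoted oligomerisation of the electron-rich diarylethene. The fallback sets out from 4 and comes back at 9; it makes C4 by asymmetric aryl addition instead of hydropalladation. Magnesium-phenoxide-directed ortho-formylation of 4 (MgCl2, Et3N, paraformaldehyde, MeCN, reflux) can only reach the free position next to the hydroxyl and should give 4,6-bis(benzyloxy)-2-hydroxy-3-[3-(4-methoxyphenyl)propanoyl]benzaldehyde F1. Wittig olefination of the aldehyde (the ketone does not react with a stabilised ylide) with ethyl (triphenylphosphoranylidene)acetate in refluxing N,N-diethylaniline should give ethyl (E)-3-{4,6-bis(benzyloxy)-2-hydroxy-3-[3-(4-methoxyphenyl)propanoyl]phenyl}prop-2-enoate F2. This ester is not isolated; it isomerises and lactonises in the hot medium to 5,7-bis(benzyloxy)-8-[3-(4-methoxyphenyl)propanoyl]-2H-chromen-2-one F3. Hayashi–Miyaura rhodium-catalysed asymmetric 1,4-addition of phenylboronic acid (Rh(acac)(C2H4)2, the suitable SEGPHOS antipode, dioxane/H2O, 60 °C) then places the phenyl group at C4 and gives 9.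

Step 4. What may go wrong: slow oxidative addition and transmetalation at the doubly ortho-substituted iodide, so that protodeboronation of the alkenyl boronate outruns coupling. The fallback sets out from 5 and comes back at 7; it builds the 1,1-diarylethene by a carbene route instead of transmetalation. A Barluenga coupling of 5 with acetophenone N-tosylhydrazone (Pd2(dba)3, XPhos, LiOtBu, dioxane, 100 °C) generates the diazo compound in the flask, the palladium carbene takes up the aryl group by migratory insertion, and β-hydride elimination gives 7 directly. New compounds on this way: none F0.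

Step 3. What may go wrong: iodination at the ring carbon between the two benzyloxy groups or on the anisyl ring, which would misplace or lose the alkene site. The fallback sets out from 1 and comes back at 7, bypassing steps 3 and 4; the alkene is made from a benzophenone and the side chain is attached by a strictly ortho-selective formylation. BF3·OEt2-mediated acylation of 1 with benzoic acid should give 2,4,6-trihydroxybenzophenone F4. Benzylation (BnBr, K2CO3, DMF) leaves the chelated hydroxyl free and gives [4,6-bis(benzyloxy)-2-hydroxyphenyl](phenyl)methanone F5. Excess MeMgBr in THF adds to the ketone to give racemic 3,5-bis(benzyloxy)-2-(1-hydroxy-1-phenylethyl)phenol F6, which loses water with catalytic pyridinium p-toluenesulfonate in warm toluene to give 3,5-bis(benzyloxy)-2-(1-phenylethenyl)phenol F7. Ortho-formylation (MgCl2, Et3N, paraformaldehyde, MeCN, reflux) at the single free position next to the hydroxyl gives 4,6-bis(benzyloxy)-2-hydroxy-3-(1-phenylethenyl)benzaldehyde F8. Addition of 2-(4-methoxyphenyl)ethylmagnesium bromide (2.2 equiv, THF, 0 °C) gives racemic 1-[4,6-bis(benzyloxy)-2-hydroxy-3-(1-phenylethenyl)phenyl]-3-(4-methoxyphenyl)propan-1-ol F9, and oxidation of this benzylic alcohol with MnO2 in CH2Cl2 gives 7.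

**Further compounds**
F1 | step 5 | 4,6-bis(benzyloxy)-2-hydroxy-3-[3-(4-methoxyphenyl)propanoyl]benzaldehyde | COc1ccc(CCC(=O)c2c(O)c(C=O)c(OCc3ccccc3)cc2OCc2ccccc2)cc1
F2 | step 5 | ethyl (E)-3-{4,6-bis(benzyloxy)-2-hydroxy-3-[3-(4-methoxyphenyl)propanoyl]phenyl}prop-2-enoate | CCOC(=O)/C=C/c1c(O)c(C(=O)CCc2ccc(OC)cc2)c(OCc2ccccc2)cc1OCc1ccccc1
F3 | step 5 | 5,7-bis(benzyloxy)-8-[3-(4-methoxyphenyl)propanoyl]-2H-chromen-2-one | COc1ccc(CCC(=O)c2c(OCc3ccccc3)cc(OCc3ccccc3)c3ccc(=O)oc23)cc1
F0 | step 4 | none | none
F4 | step 3 | 2,4,6-trihydroxybenzophenone | O=C(c1ccccc1)c1c(O)cc(O)cc1O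
F5 | step 3 | [4,6-bis(benzyloxy)-2-hydroxyphenyl](phenyl)methanone | O=C(c1ccccc1)c1c(O)cc(OCc2ccccc2)cc1OCc1ccccc1
F6 | step 3 | 3,5-bis(benzyloxy)-2-(1-hydroxy-1-phenylethyl)phenol (racemic) | CC(O)(c1ccccc1)c1c(O)cc(OCc2ccccc2)cc1OCc1ccccc1
F7 | step 3 | 3,5-bis(benzyloxy)-2-(1-phenylethenyl)phenol | C=C(c1ccccc1)c1c(O)cc(OCc2ccccc2)cc1OCc1ccccc1
F8 | step 3 | 4,6-bis(benzyloxy)-2-hydroxy-3-(1-phenylethenyl)benzaldehyde | C=C(c1ccccc1)c1c(O)c(C=O)c(OCc2ccccc2)cc1OCc1ccccc1
F9 | step 3 | 1-[4,6-bis(benzyloxy)-2-hydroxy-3-(1-phenylethenyl)phenyl]-3-(4-methoxyphenyl)propan-1-ol (racemic) | C=C(c1ccccc1)c1c(O)c(C(O)CCc2ccc(OC)cc2)c(OCc2ccccc2)cc1OCc1ccccc1
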